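A one-step world has one clock, but this flask has a ladder of 4 exchanges, and the question concerns the top two rungs.

| setting | south-west | south-east | north | north-east | north-west |
|---|---|---|---|---|---|
| starting complex | 0.10 M | 0.10 M | 0.10 M (fed, over 40 h) | 0.10 M (fed, over 40 h) | 0.10 M (fed, over 10 h) |
| incoming ligand | 0.400 M (in portions, 2, over 40 h) | 0.400 M | 0.400 M | 0.400 M | 0.400 M |
| protic impurity | 2.00 mM | 2.00 mM | 2.00 mM | 2.00 mM | 2.00 mM |
| temperature | 25 °C | 25 °C |  | 25 °C | 25 °C |
| time | 50 h | 50 h | 50 h | 50 h | 50 h |
| remark | first portion at the start, last at 40 h | everything together at the start | the addition at −5 °C, then warmed to 25 °C; the feed brings no volume worth counting | all else is in the flask from the start; the feed brings no volume worth counting | all else is in the flask from the start; the feed brings no volume worth counting |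

- the flask with the highest share of complex with three exchanged in complex with three exchanged plus complex with four exchanged ("all alike" if they lie within 1.5 percentage points) (south-west / south-east / north / north-east / north-west / all alike)
- share of complex with three exchanged in complex with three exchanged plus complex with four exchanged at the end, south-west
- share of complex with three exchanged in complex with three exchanged plus complex with four exchanged at the end, south-east
- share of complex with three exchanged in complex with three exchanged plus complex with four exchanged at the end, north
- share of complex with three exchanged in complex with three exchanged plus complex with four exchanged at the end, north-east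
- share of complex with three exchanged in complex with three exchanged plus complex with four exchanged at the end, north-west

- at 25 °C the constants are as listed, elsewhere as the activation energies and enthalpies make them

The reckoning here concerns north, where the feed runs at −5 °C. It takes the two middle exchanges, with activation energies of 81.0 kJ mol⁻¹ and 84.0 kJ mol⁻¹, as standing still during that feed, and it treats the warming as instant. So the climb begins at 40 h and the warm window lasts 10.0 h, against 50 h at 25 °C in the other flasks. The first exchange has a forward half-life of 5.72 h at the charged ligand, so it can reach its balance inside that window.

Let f be the fraction of the starting complex charge exchanged once. With incoming ligand taken as charged, f²/(1−f) equals 0.113 times the ratio of the ligand charge to the complex charge, which is 0.452. That gives f = 48.3%, and so 87.9% of the ligand charge remains.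

At that ligand level, a complex with three exchanged moves on with a clock of 10.9 h, the way back left out. This is a pseudo-first-order time, and it is close to the window. The passage number, the warm window divided by this clock, is therefore 0.918. A share read this way is under kinetic, not thermodynamic, control.

With a steady supply of complex with three exchanged through the window, the part not yet moved on is (1−e⁻ˣ)/x, or 65.4%. The steady supply is the weak link. Complex with two exchanged starts the window as good as absent in this picture, so the supply grows roughly in proportion to time, and younger material has had less time to pass on. The share then becomes 2(x−1+e⁻ˣ)/x², which gives 75.3%. With the clock running for the shorter time there, the choice falls on north.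

The forecast also names north, with 80% there, and gives 65% for south-west, 63% for south-east, 63.5% for north-east and 63% for north-west. Of the cold feed it says “almost nothing happens”. Its north stands above the reckoning here, and this reckoning offers no figure for the other flasks.

    protic impurity + starting complex → quenched substrate (k1 = 0.00100 M⁻¹ s⁻¹, Ea1 = 56.0 kJ mol⁻¹)
    complex with one exchanged + incoming ligand ⇌ leaving ligand + complex with two exchanged (K2 = 0.079, k2 = 3.50 × 10⁻⁵ M⁻¹ s⁻¹, Ea2 = 81.0 kJ mol⁻¹, ΔH2 = −89.0 kJ mol⁻¹)
    starting complex + incoming ligand ⇌ leaving ligand + complex with one exchanged (K3 = 0.113, k3 = 8.42 × 10⁻⁵ M⁻¹ s⁻¹, Ea3 = 64.0 kJ mol⁻¹, ΔH3 = −42.0 kJ mol⁻¹)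
    complex with three exchanged + incoming ligand ⇌ leaving ligand + complex with four exchanged (K4 = 0.19, k4 = 7.25 × 10⁻⁵ M⁻¹ s⁻¹, Ea4 = 60.0 kJ mol⁻¹, ΔH4 = −61.0 kJ mol⁻¹)
    complex with two exchanged + incoming ligand ⇌ leaving ligand + complex with three exchanged (K5 = 4.27, k5 = 4.77 × 10⁻⁵ M⁻¹ s⁻¹, Ea5 = 84.0 kJ mol⁻¹, ΔH5 = −14.0 kJ mol⁻¹)
    (constants at 25 °C)

The simulation gives north as the highest, at 77.9%, against 63.7% in south-west, 62.1% in south-east, 61.4% in north-east and 61.9% in north-west. After 50.0 h, north holds 2.07% of the starting complex charge as complex with three exchanged and 0.586% as complex with four exchanged. The passage number goes next to a neighbour of north charged with 0.025 M of starting complex. There, the same reckoning has more of that smaller charge exchanged once and the ligand nearer its charge, and the number becomes 0.997, so the growing-supply share is 73.6%. That neighbour reads 75.3%.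

The constants used here stand for no real mixture.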